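**Retrosynthetic overview**
1. The p-quinone methide comes from loss of water from a bis(4-hydroxyphenyl)(aryl)carbinol, which one global desilylation releases in the last step.
2. The carbinol comes from a methyl biphenyl-2-carboxylate and two 4-(silyloxy)phenyllithium units (double 1,2-addition).
3. The central 1,2,3,4-tetrasubstituted ring comes from methyl 2-bromo-6-chloro-3-(silyloxymethyl)benzoate: C–Br by Sonogashira (alkyne arm) first, C–Cl by Suzuki–Miyaura (aryl arm) second.
4. That ester comes from lithiation between Br and Cl of O-silylated 2-bromo-4-chlorobenzyl alcohol, followed by ClCO2Me.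
5. No ring is built. All five six-membered rings are bought as benzenes and joined in the order central ring, alkyne-phenol ring, biaryl ring, the two carbinol rings. The cyclohexadienone ring arises last by dearomatising one carbinol ring.

Assumption: the SMILES holds no stereodescriptor and no stereocentre. Its only stereo-element is the axis between the central ring and the quinone methide carbon, and the fast phenol/quinone methide proton shift levels it. The compound is therefore made as drawn and no step needs stereocontrol. TBS = tert-butyldimethylsilyl; TBSO = its ether oxygen.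

**Step 1**
Reactants: 1 (2-bromo-4-chlorophenyl)methanol
Product: 2 [(2-bromo-4-chlorobenzyl)oxy](tert-butyl)dimethylsilane
Conditions: TBSCl (1.2 equiv), imidazole (2 equiv), CH2Cl2, 0 °C → rt
Reagents that add atoms: tert-butyldimethylsilyl chloride (TBSCl), CC(C)(C)[Si](C)(C)Cl
Why: Imidazole-promoted O-silylation (silyl ether protection) removes the only acidic proton so that the benzylic oxygen survives the lithium amide, both palladium couplings and the aryllithium, and no stereocentre is formed.

**Step 2**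
Reactants: 2 [(2-bromo-4-chlorobenzyl)oxy](tert-butyl)dimethylsilane
Product: 4 methyl 2-bromo-6-chloro-3-(TBSO-methyl)benzoate, via aryllithium 3 (not isolated)
Conditions: LiN(i-Pr)2 (1.1 equiv), THF, −78 °C, 1 h; then ClCO2Me (3 equiv), −78 °C → rt
Reagents that add atoms: methyl chloroformate, COC(=O)Cl
Why: Directed ortho-lithiation: the ring C–H flanked by Br and Cl is by far the most acidic one, the 2,6-dihaloaryllithium holds at −78 °C without benzyne loss or halogen dance, and its acylation by the chloroformate stops at the ester because the di-ortho-halogenated carbonyl is shielded from a second attack.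

**Step 3**
Reactants: 5 4-ethynylphenol
Product: 6 tert-butyl(4-ethynylphenoxy)dimethylsilane
Conditions: TBSCl (1.1 equiv), imidazole (2 equiv), CH2Cl2, 0 °C → rt
Reagents that add atoms: tert-butyldimethylsilyl chloride (TBSCl), CC(C)(C)[Si](C)(C)Cl
Why: The same imidazole-promoted O-silylation masks the phenol against the aryllithium of step 6 and stabilises the polymerisation-prone ethynylphenol.

**Step 4**
Reactants: 4 methyl 2-bromo-6-chloro-3-(TBSO-methyl)benzoate; 6 tert-butyl(4-ethynylphenoxy)dimethylsilane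
Product: 7 methyl 6-chloro-3-(TBSO-methyl)-2-{[4-(TBSO)phenyl]ethynyl}benzoate
Conditions: PdCl2(PPh3)2 (5 mol %), CuI (10 mol %), Et3N/THF 1:1, degassed, slow addition of 6 (1.3 equiv), 70 °C
Reagents that add atoms: none
Why: Sonogashira coupling: PPh3-ligated zerovalent palladium inserts only into the ester-activated C–Br bond, the C–Cl bond being inert to this catalyst, and the small copper acetylide can reach the di-ortho-substituted arylpalladium centre.

**Step 5**
Reactants: 7 methyl 6-chloro-3-(TBSO-methyl)-2-{[4-(TBSO)phenyl]ethynyl}benzoate; 8 [4-(TBSO)phenyl]boronic acid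
Product: 9 methyl 4'-(TBSO)-4-(TBSO-methyl)-3-{[4-(TBSO)phenyl]ethynyl}biphenyl-2-carboxylate
Conditions: Pd(OAc)2 (5 mol %), SPhos (10 mol %), K3PO4 (2 equiv), toluene/H2O 20:1, 90 °C
Reagents that add atoms: none
Why: Suzuki–Miyaura coupling: the bulky electron-rich phosphine SPhos lets zerovalent palladium insert into the remaining ortho-ester-activated C–Cl bond, the boronic acid partner is unhindered, the new biaryl axis carries a symmetric para-substituted ring so no stereo-element arises, and ester, alkyne and silyl ethers tolerate the biphasic phosphate base.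

**Step 6**
Reactants: 9 methyl 4'-(TBSO)-4-(TBSO-methyl)-3-{[4-(TBSO)phenyl]ethynyl}biphenyl-2-carboxylate; 10 (4-bromophenoxy)(tert-butyl)dimethylsilane
Product: 13 [4'-(TBSO)-4-(TBSO-methyl)-3-{[4-(TBSO)phenyl]ethynyl}biphenyl-2-yl]bis[4-(TBSO)phenyl]methanol, via aryllithium 11 (not isolated), via diaryl ketone 12 (not isolated)
Conditions: 10 (5 equiv), n-BuLi (4.8 equiv), THF, −78 °C, 30 min; then 9, −78 °C → rt; H2O quench
Reagents that add atoms: none
Why: Bromine–lithium exchange is followed by double 1,2-addition of the aryllithium to the non-enolisable ester (ketone 12 forms on collapse of the first adduct and is more electrophilic than the ester), which is feasible because one neighbour is only a slim sp-carbon arm, so the carbonyl is about as shielded as in the biphenyl-2-carboxylates that routinely take up two aryllithiums, and the new carbinol carbon bears two identical aryl groups and so is no stereocentre.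

**Step 7**
Reactants: 13 [4'-(TBSO)-4-(TBSO-methyl)-3-{[4-(TBSO)phenyl]ethynyl}biphenyl-2-yl]bis[4-(TBSO)phenyl]methanol
Product: 15 selaginellin, via pentaol 14 (not isolated)
Conditions: Bu4NF (6 equiv), AcOH (6 equiv), THF, 0 °C → rt
Reagents that add atoms: none
Why: Fluoride-driven cleavage of all five Si–O bonds gives pentaol 14, whose doubly para-hydroxy-stabilised C–OH ionises under the acetic acid buffer and loses water (1,6-elimination, fuchsone formation) to the conjugated p-quinone methide, while the buffer keeps the benzylic alcohol protonated so that it does not add to the neighbouring alkyne, and no stereocentre is created.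

**Compound list**
1 | (2-bromo-4-chlorophenyl)methanol | OCc1ccc(Cl)cc1Br | starting material
2 | [(2-bromo-4-chlorobenzyl)oxy](tert-butyl)dimethylsilane | CC(C)(C)[Si](C)(C)OCc1ccc(Cl)cc1Br | intermediate
3 | [2-bromo-6-chloro-3-(TBSO-methyl)phenyl]lithium | [Li]c1c(Cl)ccc(CO[Si](C)(C)C(C)(C)C)c1Br | intermediate
4 | methyl 2-bromo-6-chloro-3-(TBSO-methyl)benzoate | COC(=O)c1c(Cl)ccc(CO[Si](C)(C)C(C)(C)C)c1Br | intermediate
5 | 4-ethynylphenol | C#Cc1ccc(O)cc1 | starting material
6 | tert-butyl(4-ethynylphenoxy)dimethylsilane | C#Cc1ccc(O[Si](C)(C)C(C)(C)C)cc1 | intermediate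
7 | methyl 6-chloro-3-(TBSO-methyl)-2-{[4-(TBSO)phenyl]ethynyl}benzoate | COC(=O)c1c(Cl)ccc(CO[Si](C)(C)C(C)(C)C)c1C#Cc1ccc(O[Si](C)(C)C(C)(C)C)cc1 | intermediate
8 | [4-(TBSO)phenyl]boronic acid | CC(C)(C)[Si](C)(C)Oc1ccc(B(O)O)cc1 | starting material
9 | methyl 4'-(TBSO)-4-(TBSO-methyl)-3-{[4-(TBSO)phenyl]ethynyl}biphenyl-2-carboxylate | COC(=O)c1c(-c2ccc(O[Si](C)(C)C(C)(C)C)cc2)ccc(CO[Si](C)(C)C(C)(C)C)c1C#Cc1ccc(O[Si](C)(C)C(C)(C)C)cc1 | intermediate
10 | (4-bromophenoxy)(tert-butyl)dimethylsilane | CC(C)(C)[Si](C)(C)Oc1ccc(Br)cc1 | starting material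
11 | [4-(TBSO)phenyl]lithium | [Li]c1ccc(O[Si](C)(C)C(C)(C)C)cc1 | intermediate
12 | [4'-(TBSO)-4-(TBSO-methyl)-3-{[4-(TBSO)phenyl]ethynyl}biphenyl-2-yl][4-(TBSO)phenyl]methanone | O=C(c1ccc(O[Si](C)(C)C(C)(C)C)cc1)c1c(-c2ccc(O[Si](C)(C)C(C)(C)C)cc2)ccc(CO[Si](C)(C)C(C)(C)C)c1C#Cc1ccc(O[Si](C)(C)C(C)(C)C)cc1 | intermediate
13 | [4'-(TBSO)-4-(TBSO-methyl)-3-{[4-(TBSO)phenyl]ethynyl}biphenyl-2-yl]bis[4-(TBSO)phenyl]methanol | OC(c1ccc(O[Si](C)(C)C(C)(C)C)cc1)(c1ccc(O[Si](C)(C)C(C)(C)C)cc1)c1c(-c2ccc(O[Si](C)(C)C(C)(C)C)cc2)ccc(CO[Si](C)(C)C(C)(C)C)c1C#Cc1ccc(O[Si](C)(C)C(C)(C)C)cc1 | intermediate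
14 | [4'-hydroxy-4-(hydroxymethyl)-3-[(4-hydroxyphenyl)ethynyl]biphenyl-2-yl]bis(4-hydroxyphenyl)methanol | OCc1ccc(-c2ccc(O)cc2)c(C(O)(c2ccc(O)cc2)c2ccc(O)cc2)c1C#Cc1ccc(O)cc1 | intermediate
15 | selaginellin, 4-{[4'-hydroxy-4-(hydroxymethyl)-3-[(4-hydroxyphenyl)ethynyl]biphenyl-2-yl](4-hydroxyphenyl)methylidene}cyclohexa-2,5-dien-1-one | O=C1C=CC(=C(c2ccc(O)cc2)c2c(-c3ccc(O)cc3)ccc(CO)c2C#Cc2ccc(O)cc2)C=C1 | target

**Total step count:** 7
**Longest linear sequence:** 6 steps (steps 1, 2, 4, 5, 6, 7). Step 3 is a one-step side branch.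

**Three steps most likely to fail**

**Step 6** (double aryllithium addition to a di-ortho-substituted ester; it may stall at the ester or at ketone 12). The fallback swaps the order of the last two C–C bond formations. It sets out from 7 and comes back at 13. In 7 the ester is flanked only by Cl and the slim alkynyl arm. Aryllithium 11 (from 10 and n-BuLi, THF, −78 °C → 0 °C) should therefore add twice with ease, passing through the chloro ketone F1 to give the chloro carbinol F2. The aryl arm is then put in last by Suzuki–Miyaura coupling of F2 with 8 (Pd(OAc)2, SPhos, K3PO4, toluene/H2O, 100 °C). In that coupling the steric load falls on a catalyst made for hindered aryl chlorides and no longer on a carbonyl addition.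

**Step 4** (Sonogashira coupling at a bromide flanked by CO2Me and CH2OTBS; slow oxidative addition lets 6 dimerise oxidatively). The fallback reverses the roles of the partners. It sets out from 4 and comes back at 7.
- Bromine–magnesium exchange (i-PrMgCl·LiCl, THF, −30 °C), which is insensitive to the crowding and spares Cl and the shielded ester, gives the arylmagnesium chloride F3.
- DMF converts it into the aldehyde methyl 6-chloro-2-formyl-3-(TBSO-methyl)benzoate F4.
- Ohira–Bestmann homologation (dimethyl (1-diazo-2-oxopropyl)phosphonate, K2CO3, MeOH, rt) gives the terminal alkyne methyl 6-chloro-2-ethynyl-3-(TBSO-methyl)benzoate F5.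
- F5 is coupled at rt (PdCl2(PPh3)2, CuI, Et3N) with purchased, unhindered tert-butyl(4-iodophenoxy)dimethylsilane (CC(C)(C)[Si](C)(C)Oc1ccc(I)cc1), so palladium never has to insert next to two ortho groups.

**Step 7** (five silyl ethers removed at once; a freed benzylic alkoxide could close 5-exo-dig onto the alkyne, and the product is sensitive). The fallback is a staged, chemoselective unmasking. It sets out from 13 and comes back at 15. KHF2 in MeOH/THF at rt cleaves only the four aryl silyl ethers. The resulting tetraphenol carbinol F6 loses water in the flask to give the quinone methide that still carries its primary silyl ether, selaginellin O-TBS ether F7. The primary TBS group is then taken off under weakly acidic, non-nucleophilic conditions (AcOH/THF/H2O 3:1:1, rt). The benzylic hydroxyl is thus never present as an alkoxide beside the alkyne.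

**Further compounds**
F1 | step 6 | [6-chloro-3-(TBSO-methyl)-2-{[4-(TBSO)phenyl]ethynyl}phenyl][4-(TBSO)phenyl]methanone | O=C(c1ccc(O[Si](C)(C)C(C)(C)C)cc1)c1c(Cl)ccc(CO[Si](C)(C)C(C)(C)C)c1C#Cc1ccc(O[Si](C)(C)C(C)(C)C)cc1
F2 | step 6 | [6-chloro-3-(TBSO-methyl)-2-{[4-(TBSO)phenyl]ethynyl}phenyl]bis[4-(TBSO)phenyl]methanol | OC(c1ccc(O[Si](C)(C)C(C)(C)C)cc1)(c1ccc(O[Si](C)(C)C(C)(C)C)cc1)c1c(Cl)ccc(CO[Si](C)(C)C(C)(C)C)c1C#Cc1ccc(O[Si](C)(C)C(C)(C)C)cc1
F3 | step 4 | [3-chloro-2-(methoxycarbonyl)-6-(TBSO-methyl)phenyl]magnesium chloride | COC(=O)c1c(Cl)ccc(CO[Si](C)(C)C(C)(C)C)c1[Mg]Cl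
F4 | step 4 | methyl 6-chloro-2-formyl-3-(TBSO-methyl)benzoate | COC(=O)c1c(Cl)ccc(CO[Si](C)(C)C(C)(C)C)c1C=O
F5 | step 4 | methyl 6-chloro-2-ethynyl-3-(TBSO-methyl)benzoate | COC(=O)c1c(Cl)ccc(CO[Si](C)(C)C(C)(C)C)c1C#C
F6 | step 7 | [4'-hydroxy-3-[(4-hydroxyphenyl)ethynyl]-4-(TBSO-methyl)biphenyl-2-yl]bis(4-hydroxyphenyl)methanol | OC(c1ccc(O)cc1)(c1ccc(O)cc1)c1c(-c2ccc(O)cc2)ccc(CO[Si](C)(C)C(C)(C)C)c1C#Cc1ccc(O)cc1
F7 | step 7 | selaginellin O-TBS ether (primary benzylic silyl ether of 15) | O=C1C=CC(=C(c2ccc(O)cc2)c2c(-c3ccc(O)cc3)ccc(CO[Si](C)(C)C(C)(C)C)c2C#Cc2ccc(O)cc2)C=C1
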